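**Strategy.** The route rests on reading the C6=C7 alkene of ring B, flanked by C5 and C8 with the C9–C10 bond opposite, as the mark of a [4+2] union of a C5=C6–C7=C8 diene with a C9=C10 dienophile tied together through C1–C4. One aluminium-promoted intramolecular Diels–Alder reaction of an open-chain trienimide should form C5–C10 and C8–C9, close rings A and B together and set C5, C9 and C10 absolutely (C8 is corrected later by equilibration). The precursor is an (E)-3-methylenoyl imide of (R)-4-benzyl-2-oxazolidinone whose gem-dimethyl tether ends in a (Z)-2-silyloxy diene bearing a tert-butyl ester; the enol ether later fixes the 6-ene position.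

Key step: step 10

Remark: atoms carry labdane labels (ring A: C1–C5 and C10; ring B: C5–C10; C11 on C9; C17 on C8; side chain C11–C16). Compounds 1, 10 and 31 are taken as commercially available. TBS = tert-butyldimethylsilyl, TBDPS = tert-butyldiphenylsilyl.

Step 1
Reactants: 1 5-chloropent-1-yne
Product: 4 (E)-6-chloro-3-methylhex-2-en-1-ol, via alkenyldimethylalane 2 (not isolated), via lithium alkenylalanate 3 (not isolated)
Conditions: Me3Al, Cp2ZrCl2 (25 mol %), CH2Cl2, 0 °C → rt; volatiles removed; n-BuLi, hexane/THF, –78 → 0 °C; (CH2O)n, rt; aq. HCl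
Reagents that add atoms: trimethylaluminium C[Al](C)C; paraformaldehyde, reacting as formaldehyde C=O
Why: Zirconocene-catalysed carboalumination adds CH3 and aluminium syn across the terminal alkyne with aluminium on the terminal carbon, and the derived alanate is hydroxymethylated with retention, so the E trisubstituted C9=C10 alkene (chain trans to C11) should form while the primary chloride stays intact.

Step 2
Reactants: 4 (E)-6-chloro-3-methylhex-2-en-1-ol
Product: 5 (E)-tert-butyl[(6-chloro-3-methylhex-2-en-1-yl)oxy]dimethylsilane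
Conditions: TBSCl, imidazole, DMF, rt
Reagents that add atoms: tert-butyldimethylsilyl chloride CC(C)(C)[Si](C)(C)Cl
Why: Imidazole-promoted silylation of the primary allylic alcohol is routine and masks the hydroxyl for the Grignard and enolate steps that follow.

Step 3
Reactants: 5 (E)-tert-butyl[(6-chloro-3-methylhex-2-en-1-yl)oxy]dimethylsilane; 6 mesityl oxide
Product: 9 (E)-10-(tert-butyldimethylsilyloxy)-4,4,8-trimethyldec-8-en-2-one, via Grignard reagent 7 (not isolated), via trimethylsilyl enol ether 8 (not isolated)
Conditions: Mg, BrCH2CH2Br (cat.), THF, reflux; CuBr·SMe2 (10 mol %), TMSCl, 6, THF, –40 → 0 °C; K2CO3, MeOH, rt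
Reagents that add atoms: none
Why: Copper-catalysed, TMSCl-accelerated 1,4-addition of a primary alkyl Grignard reagent to a β,β-disubstituted enone is a standard way to a quaternary carbon (here C4), and mild methanolysis of the silyl enol ether should return the methyl ketone without loss of the allylic TBS ether.

Step 4
Reactants: 9 (E)-10-(tert-butyldimethylsilyloxy)-4,4,8-trimethyldec-8-en-2-one; 10 tert-butyl glyoxylate
Product: 12 tert-butyl (E)-12-(tert-butyldimethylsilyloxy)-2-hydroxy-6,6,10-trimethyl-4-oxododec-10-enoate (racemic at the carbinol carbon), via lithium enolate 11 (not isolated)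
Conditions: LDA, THF, –78 °C; 10, –78 °C; aq. NH4Cl
Reagents that add atoms: none
Why: Kinetic deprotonation should occur at the methyl group (C7) because the other α-position is a neopentyl CH2, and the enolate adds to the highly electrophilic glyoxylate aldehyde in an aldol addition whose racemic carbinol centre is removed in step 5.

Step 5
Reactants: 12 tert-butyl (E)-12-(tert-butyldimethylsilyloxy)-2-hydroxy-6,6,10-trimethyl-4-oxododec-10-enoate
Product: 14 tert-butyl (2E,10E)-12-(tert-butyldimethylsilyloxy)-6,6,10-trimethyl-4-oxododeca-2,10-dienoate, via mesylate 13 (not isolated)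
Conditions: MsCl, Et3N, CH2Cl2, 0 °C → rt
Reagents that add atoms: none
Why: Mesylation followed by E1cB elimination through the ketone enolate should give the doubly conjugated C7=C8 alkene with the thermodynamically preferred E geometry.

Step 6
Reactants: 14 tert-butyl (2E,10E)-12-(tert-butyldimethylsilyloxy)-6,6,10-trimethyl-4-oxododeca-2,10-dienoate
Product: 15 tert-butyl (2E,10E)-12-hydroxy-6,6,10-trimethyl-4-oxododeca-2,10-dienoate
Conditions: HF·pyridine, pyridine, THF, 0 °C → rt
Reagents that add atoms: none
Why: Buffered fluoride desilylation frees the C11 hydroxyl without a nucleophilic base that could add to the oxo-enoate or an acid strong enough to cleave the tert-butyl ester.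

Step 7
Reactants: 15 tert-butyl (2E,10E)-12-hydroxy-6,6,10-trimethyl-4-oxododeca-2,10-dienoate
Product: 17 (2E,10E)-12-tert-butoxy-3,7,7-trimethyl-9,12-dioxododeca-2,10-dienoic acid, via enal 16 (not isolated)
Conditions: TEMPO (10 mol %), PhI(OAc)2, CH2Cl2, rt; then NaClO2, NaH2PO4, 2-methylbut-2-ene, t-BuOH/H2O, rt
Reagents that add atoms: sodium chlorite [Na+].[O-]Cl=O
Why: Oxoammonium oxidation of the allylic alcohol stops at the enal without E/Z scrambling, and the Pinnick oxidation then gives the acid while the electron-poor alkene and the trisubstituted alkene are protected by the hypochlorite scavenger.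

Step 8
Reactants: 17 (2E,10E)-12-tert-butoxy-3,7,7-trimethyl-9,12-dioxododeca-2,10-dienoic acid; 18 (R)-4-benzyl-2-oxazolidinone
Product: 20 tert-butyl (2E,10E)-12-[(R)-4-benzyl-2-oxooxazolidin-3-yl]-6,6,10-trimethyl-4,12-dioxododeca-2,10-dienoate, via mixed pivalic anhydride 19 (not isolated)
Conditions: PivCl, Et3N, THF, –20 °C; then 18, LiCl, –20 °C → rt
Reagents that add atoms: none
Why: N-Acylation of the lithium-chloride-activated oxazolidinone by the mixed anhydride occurs at the less hindered enoyl carbonyl and avoids an acid chloride or ketene that could scramble the C9=C10 geometry.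

Step 9
Reactants: 20 tert-butyl (2E,10E)-12-[(R)-4-benzyl-2-oxooxazolidin-3-yl]-6,6,10-trimethyl-4,12-dioxododeca-2,10-dienoate
Product: 21 tert-butyl (2E,4Z,10E)-12-[(R)-4-benzyl-2-oxooxazolidin-3-yl]-4-(tert-butyldimethylsilyloxy)-6,6,10-trimethyl-12-oxododeca-2,4,10-trienoate
Conditions: TBSOTf, Et3N, CH2Cl2, –78 → 0 °C
Reagents that add atoms: tert-butyldimethylsilyl triflate CC(C)(C)[Si](C)(C)OS(=O)(=O)C(F)(F)F
Why: Soft enolisation of the ketone can only go towards C5 (C7 is vinylic), and the Z enol ether should prevail because the quaternary C4 avoids the C7 vinyl group, which places the tether on the outside of the C5=C6–C7=C8 diene as the cycloaddition requires.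

Step 10
Reactants: 21 tert-butyl (2E,4Z,10E)-12-[(R)-4-benzyl-2-oxooxazolidin-3-yl]-4-(tert-butyldimethylsilyloxy)-6,6,10-trimethyl-12-oxododeca-2,4,10-trienoate
Product: 22 trans-fused cycloadduct: C9 acyl oxazolidinone; C8 tert-butyl ester cis to C11 (axial); C6 TBS enol ether (C6=C7); 5-H trans to 10-CH3; C11 cis to 10-CH3
Conditions: Me2AlCl (2.5 equiv), CH2Cl2, –30 → 0 °C; pH 7 buffer/Rochelle salt
Reagents that add atoms: none
Why: Excess Me2AlCl turns the imide into a cationic two-point aluminium chelate with an s-cis enoyl group, and the nucleophilic C5 terminus of the 2-silyloxy diene then bonds to C10 while C9 bonds to C8 in an asynchronous, carbonyl-endo [4+2] event (at the limit a Mukaiyama–Michael/Michael sequence) that leaves the C6=C7 silyl enol ether. The closest known reaction type is the Lewis-acid-promoted type 1 intramolecular Diels–Alder reaction of oxazolidinone trienimides, which gives trans-fused bicycles. Ring B is the cyclohexene made by the cycloaddition itself (a 6-endo closure onto C8 in the stepwise picture), and ring A closes as the C1–C4 tether folds in a chair for a 6-exo attack on C10, helped by the gem-dimethyl group. C9 and C10 are set by attack on the enimide face away from the benzyl group of the (R)-auxiliary in the chelate, the E alkene puts the C10 methyl cis to C11, the tether-anti (carbonyl-endo) geometry makes 5-H trans to the C10 methyl, and the outside position of the ester on the E-enoate puts the C8 ester cis to C11 (axial), which step 14 corrects. The step needs facial and endo selectivity plus survival of the silyl enol ether: the first two should come from chelation (more than two equivalents of Me2AlCl, since the ester also binds aluminium) and from the Z enol ether that holds C4 on the outside of the diene, the last from low temperature and a buffered work-up.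

Step 11
Reactants: 22 trans-fused cycloadduct
Product: 23 C11 primary alcohol (C8 ester cis to C11; C6 TBS enol ether)
Conditions: LiBH4, MeOH (2 equiv), Et2O, 0 °C; aq. NH4Cl
Reagents that add atoms: none
Why: Methanol-activated LiBH4 reduces the exocyclic imide carbonyl to the primary alcohol and releases the auxiliary, while the tert-butyl ester and the silyl enol ether are inert at 0 °C and a cold quench limits lactonisation onto the cis ester.

Step 12
Reactants: 23 C11 primary alcohol
Product: 24 C11 aldehyde (C8 ester cis to C11; C6 TBS enol ether)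
Conditions: DMP, NaHCO3, CH2Cl2, 0 °C
Reagents that add atoms: none
Why: Buffered Dess–Martin oxidation converts the hindered primary alcohol into the aldehyde under near-neutral conditions that spare the silyl enol ether and do not epimerise C9, whose formyl group is already equatorial.

Step 13
Reactants: 24 C11 aldehyde
Product: 25 C9 vinyl compound (C11=C12; C8 ester cis to C11; C6 TBS enol ether)
Conditions: Ph3PCH3Br, KOt-Bu, THF, 0 °C; then 24, 0 °C → rt
Reagents that add atoms: methyltriphenylphosphonium bromide C[P+](c1ccccc1)(c1ccccc1)c1ccccc1.[Br-]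
Why: Wittig methylenation with the small unstabilised ylide reaches even a neopentyl-type aldehyde and leaves the tert-butyl ester and the silyl enol ether untouched.

Step 14
Reactants: 25 C9 vinyl compound
Product: 27 6-ketone with the C8 ester trans to C11 (equatorial) and 5-H trans to 10-CH3, via 8-axial ketone 26 (not isolated)
Conditions: TBAF, THF, 0 °C; then KOt-Bu (0.5 equiv), t-BuOH, rt → 40 °C; aq. NH4Cl
Reagents that add atoms: none
Why: Fluoride unmasks the C6 ketone and reversible alkoxide enolisation of the tert-butyl ester should then move the C8 ester from the axial position, where it clashes 1,3-diaxially with the C10 methyl, to the equatorial one, while C5 stays in the stable trans ring fusion (thermodynamic epimerisation).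

Step 15
Reactants: 27 6-ketone with equatorial C8 ester
Product: 29 C6 enol triflate (C6=C7; C8 ester trans to C11), via potassium enolate 28 (not isolated)
Conditions: KHMDS (1.0 equiv), THF, –78 °C; PhNTf2, –78 → 0 °C
Reagents that add atoms: N-phenylbis(trifluoromethanesulfonimide) O=S(=O)(N(c1ccccc1)S(=O)(=O)C(F)(F)F)C(F)(F)F
Why: Kinetic deprotonation should take the C7 methylene because the C5 methine is buried between two quaternary carbons and the ester α-proton is less acidic, and O-triflation of that enolate locks the double bond between C6 and C7, with base kept to one equivalent so that C8 is not deprotonated afterwards.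

Step 16
Reactants: 29 C6 enol triflate
Product: 30 tert-butyl 5,5,8a-trimethyl-1-vinyl-1,2,4a,5,6,7,8,8a-octahydronaphthalene-2-carboxylate (labdane labels: C6=C7 ene; C9 vinyl; C8 ester trans to C11)
Conditions: Pd(OAc)2 (5 mol %), PPh3 (10 mol %), HCO2H, n-Bu3N, DMF, 60 °C
Reagents that add atoms: none
Why: Zerovalent palladium formed in the flask inserts into the vinyl triflate, formate delivers hydride by decarboxylation and reductive elimination gives the C6=C7 alkene exactly where the enol triflate stood (formate reduction of a vinyl triflate).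

Step 17
Reactants: 31 tert-butyldiphenyl(prop-2-yn-1-yloxy)silane
Product: 33 tert-butyl 4-(tert-butyldiphenylsilyloxy)but-2-ynoate, via lithium acetylide 32 (not isolated)
Conditions: n-BuLi, THF, –78 °C; Boc2O, –78 °C → rt
Reagents that add atoms: di-tert-butyl dicarbonate CC(C)(C)OC(=O)OC(=O)OC(C)(C)C
Why: C-Acylation of a lithium acetylide by Boc2O gives the tert-butyl ynoate directly, and the silyl ether tolerates the base.

Step 18
Reactants: 33 tert-butyl 4-(tert-butyldiphenylsilyloxy)but-2-ynoate
Product: 34 tert-butyl (Z)-4-(tert-butyldiphenylsilyloxy)-3-iodobut-2-enoate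
Conditions: NaI, AcOH, 70 °C
Reagents that add atoms: sodium iodide [Na+].[I-]
Why: Conjugate addition of iodide to the ynoate and anti protonation (hydroiodination) places iodine cis to the ester, which is the geometry needed for C12 in the target, and the acid-stable TBDPS ether and tert-butyl ester should survive warm acetic acid.

Step 19
Reactants: 30 C9 vinyl 6-ene ester; 34 tert-butyl (Z)-4-(tert-butyldiphenylsilyloxy)-3-iodobut-2-enoate
Product: 36 coupled di-tert-butyl ester with C16 TBDPS ether (C12–C13 bond; C16 trans to the C15 ester), via B-alkyl-9-BBN 35 (not isolated)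
Conditions: 9-BBN, THF, 0 °C → rt; then 34, Pd(dppf)Cl2 (5 mol %), AsPh3, Cs2CO3, DMF/H2O, rt
Reagents that add atoms: none
Why: 9-BBN hydroborates the monosubstituted C11=C12 alkene at C12 far faster than the ring cis-alkene, and B-alkyl Suzuki–Miyaura coupling with the vinyl iodide proceeds with retention of alkene geometry, the silyl ether being chosen over an acetate so that no leaving group sits next to the palladium-bearing carbon.

Step 20
Reactants: 36 coupled di-tert-butyl ester with C16 TBDPS ether
Product: 37 C16 primary allylic alcohol (di-tert-butyl ester)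
Conditions: HF·pyridine, pyridine, THF, rt
Reagents that add atoms: none
Why: Buffered fluoride desilylation avoids basic conditions that could move the C6=C7 alkene into conjugation with the C8 ester, and the hydroxymethyl group cannot lactonise because it is trans to the C15 ester.

Step 21
Reactants: 37 C16 primary allylic alcohol
Product: 38 C16 acetate (di-tert-butyl ester)
Conditions: Ac2O, pyridine, DMAP (cat.), CH2Cl2, 0 °C
Reagents that add atoms: acetic anhydride CC(=O)OC(C)=O
Why: DMAP-catalysed acetylation of the unhindered primary alcohol is routine and touches neither ester nor alkene.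

Step 22
Reactants: 38 C16 acetate (di-tert-butyl ester)
Product: 39 target CNP0108723.1
Conditions: TFA, CH2Cl2, 0 °C → rt
Reagents that add atoms: none
Why: Acidolysis cleaves both tert-butyl esters through loss of isobutene irrespective of the hindrance at C8, while the primary acetate on the electron-poor allylic position and both alkenes should be stable to anhydrous acid.

**Compound list**

1 | 5-chloropent-1-yne | C#CCCCCl | starting material
2 | [(E)-5-chloro-2-methylpent-1-en-1-yl]dimethylalane | C[Al](C)/C=C(\C)CCCCl | intermediate (not isolated)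
3 | lithium butyl[(E)-5-chloro-2-methylpent-1-en-1-yl]dimethylalanate | [Li+].CCCC[Al-](C)(C)/C=C(\C)CCCCl | intermediate (not isolated)
4 | (E)-6-chloro-3-methylhex-2-en-1-ol | OC/C=C(\C)CCCCl | intermediate
5 | (E)-tert-butyl[(6-chloro-3-methylhex-2-en-1-yl)oxy]dimethylsilane | CC(C)(C)[Si](C)(C)OC/C=C(\C)CCCCl | intermediate
6 | mesityl oxide (4-methylpent-3-en-2-one) | CC(=O)C=C(C)C | starting material
7 | [(E)-6-(tert-butyldimethylsilyloxy)-4-methylhex-4-en-1-yl]magnesium chloride | Cl[Mg]CCC/C(C)=C/CO[Si](C)(C)C(C)(C)C | intermediate (not isolated)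
8 | trimethylsilyl enol ether of 9 (C5=C6, geometry not controlled) | C[Si](C)(C)OC(C)=CC(C)(C)CCC/C(C)=C/CO[Si](C)(C)C(C)(C)C | intermediate (not isolated)
9 | (E)-10-(tert-butyldimethylsilyloxy)-4,4,8-trimethyldec-8-en-2-one | CC(=O)CC(C)(C)CCC/C(C)=C/CO[Si](C)(C)C(C)(C)C | intermediate
10 | tert-butyl glyoxylate | O=CC(=O)OC(C)(C)C | starting material
11 | lithium enolate of 9 (methyl side) | [Li+].[O-]C(=C)CC(C)(C)CCC/C(C)=C/CO[Si](C)(C)C(C)(C)C | intermediate (not isolated)
12 | tert-butyl (E)-12-(tert-butyldimethylsilyloxy)-2-hydroxy-6,6,10-trimethyl-4-oxododec-10-enoate (racemic carbinol) | CC(C)(C)OC(=O)C(O)CC(=O)CC(C)(C)CCC/C(C)=C/CO[Si](C)(C)C(C)(C)C | intermediate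
13 | 2-methanesulfonate of 12 | CC(C)(C)OC(=O)C(OS(C)(=O)=O)CC(=O)CC(C)(C)CCC/C(C)=C/CO[Si](C)(C)C(C)(C)C | intermediate (not isolated)
14 | tert-butyl (2E,10E)-12-(tert-butyldimethylsilyloxy)-6,6,10-trimethyl-4-oxododeca-2,10-dienoate | CC(C)(C)OC(=O)/C=C/C(=O)CC(C)(C)CCC/C(C)=C/CO[Si](C)(C)C(C)(C)C | intermediate
15 | tert-butyl (2E,10E)-12-hydroxy-6,6,10-trimethyl-4-oxododeca-2,10-dienoate | CC(C)(C)OC(=O)/C=C/C(=O)CC(C)(C)CCC/C(C)=C/CO | intermediate
16 | tert-butyl (2E,10E)-6,6,10-trimethyl-4,12-dioxododeca-2,10-dienoate (enal) | CC(C)(C)OC(=O)/C=C/C(=O)CC(C)(C)CCC/C(C)=C/C=O | intermediate (not isolated)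
17 | (2E,10E)-12-tert-butoxy-3,7,7-trimethyl-9,12-dioxododeca-2,10-dienoic acid | CC(C)(C)OC(=O)/C=C/C(=O)CC(C)(C)CCC/C(C)=C/C(=O)O | intermediate
18 | (R)-4-benzyl-2-oxazolidinone | O=C1OC[C@@H](Cc2ccccc2)N1 | starting material
19 | mixed pivalic anhydride of 17 | CC(C)(C)C(=O)OC(=O)/C=C(\C)CCCC(C)(C)CC(=O)/C=C/C(=O)OC(C)(C)C | intermediate (not isolated)
20 | tert-butyl (2E,10E)-12-[(R)-4-benzyl-2-oxooxazolidin-3-yl]-6,6,10-trimethyl-4,12-dioxododeca-2,10-dienoate | O=C1OC[C@@H](Cc2ccccc2)N1C(=O)/C=C(\C)CCCC(C)(C)CC(=O)/C=C/C(=O)OC(C)(C)C | intermediate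
21 | tert-butyl (2E,4Z,10E)-12-[(R)-4-benzyl-2-oxooxazolidin-3-yl]-4-(tert-butyldimethylsilyloxy)-6,6,10-trimethyl-12-oxododeca-2,4,10-trienoate (key-step precursor) | O=C1OC[C@@H](Cc2ccccc2)N1C(=O)/C=C(\C)CCCC(C)(C)/C=C(O[Si](C)(C)C(C)(C)C)/C=C/C(=O)OC(C)(C)C | intermediate
22 | tert-butyl 1-[(R)-4-benzyl-2-oxooxazolidine-3-carbonyl]-4-(tert-butyldimethylsilyloxy)-5,5,8a-trimethyl-1,2,4a,5,6,7,8,8a-octahydronaphthalene-2-carboxylate; 4a-H trans to 8a-CH3, 1-acyl cis to 8a-CH3, 2-ester cis to 1-acyl (key-step product) | O=C1OC[C@@H](Cc2ccccc2)N1C(=O)[C@@H]1[C@H](C(=O)OC(C)(C)C)C=C(O[Si](C)(C)C(C)(C)C)[C@@H]2C(C)(C)CCC[C@@]12C | intermediate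
23 | 1-(hydroxymethyl) analogue of 22 (same configuration) | OC[C@@H]1[C@H](C(=O)OC(C)(C)C)C=C(O[Si](C)(C)C(C)(C)C)[C@@H]2C(C)(C)CCC[C@@]12C | intermediate
24 | 1-formyl analogue of 22 (same configuration) | O=C[C@@H]1[C@H](C(=O)OC(C)(C)C)C=C(O[Si](C)(C)C(C)(C)C)[C@@H]2C(C)(C)CCC[C@@]12C | intermediate
25 | 1-vinyl analogue of 22 (same configuration) | C=C[C@@H]1[C@H](C(=O)OC(C)(C)C)C=C(O[Si](C)(C)C(C)(C)C)[C@@H]2C(C)(C)CCC[C@@]12C | intermediate
26 | tert-butyl 5,5,8a-trimethyl-4-oxo-1-vinyldecahydronaphthalene-2-carboxylate; trans-fused, 2-ester cis to 1-vinyl (axial) | C=C[C@@H]1[C@H](C(=O)OC(C)(C)C)CC(=O)[C@@H]2C(C)(C)CCC[C@@]12C | intermediate (not isolated)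
27 | tert-butyl 5,5,8a-trimethyl-4-oxo-1-vinyldecahydronaphthalene-2-carboxylate; trans-fused, 2-ester trans to 1-vinyl (equatorial) | C=C[C@@H]1[C@@H](C(=O)OC(C)(C)C)CC(=O)[C@@H]2C(C)(C)CCC[C@@]12C | intermediate
28 | potassium C6=C7 enolate of 27 | C=C[C@@H]1[C@@H](C(=O)OC(C)(C)C)C=C([O-])[C@@H]2C(C)(C)CCC[C@@]12C.[K+] | intermediate (not isolated)
29 | tert-butyl 5,5,8a-trimethyl-4-(trifluoromethylsulfonyloxy)-1-vinyl-1,2,4a,5,6,7,8,8a-octahydronaphthalene-2-carboxylate; 2-ester trans to 1-vinyl | C=C[C@@H]1[C@@H](C(=O)OC(C)(C)C)C=C(OS(=O)(=O)C(F)(F)F)[C@@H]2C(C)(C)CCC[C@@]12C | intermediate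
30 | tert-butyl (1R,2S,4aR,8aS)-5,5,8a-trimethyl-1-vinyl-1,2,4a,5,6,7,8,8a-octahydronaphthalene-2-carboxylate | C=C[C@@H]1[C@@H](C(=O)OC(C)(C)C)C=C[C@@H]2C(C)(C)CCC[C@@]12C | intermediate
31 | tert-butyldiphenyl(prop-2-yn-1-yloxy)silane | C#CCO[Si](c1ccccc1)(c1ccccc1)C(C)(C)C | starting material
32 | lithium acetylide of 31 | [Li]C#CCO[Si](c1ccccc1)(c1ccccc1)C(C)(C)C | intermediate (not isolated)
33 | tert-butyl 4-(tert-butyldiphenylsilyloxy)but-2-ynoate | CC(C)(C)OC(=O)C#CCO[Si](c1ccccc1)(c1ccccc1)C(C)(C)C | intermediate
34 | tert-butyl (Z)-4-(tert-butyldiphenylsilyloxy)-3-iodobut-2-enoate | CC(C)(C)OC(=O)/C=C(\I)CO[Si](c1ccccc1)(c1ccccc1)C(C)(C)C | intermediate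
35 | B-alkyl-9-borabicyclo[3.3.1]nonane from 30 (boron on C12) | B1(CC[C@@H]3[C@@H](C(=O)OC(C)(C)C)C=C[C@@H]4C(C)(C)CCC[C@@]34C)C2CCCC1CCC2 | intermediate (not isolated)
36 | di-tert-butyl ester with C16 TBDPS ether: tert-butyl 1-[(E)-4-tert-butoxy-3-(tert-butyldiphenylsilyloxymethyl)-4-oxobut-2... side chain written out in SMILES; ring configuration as in 30, C16 trans to the C15 ester | CC(C)(C)OC(=O)/C=C(/CO[Si](c1ccccc1)(c1ccccc1)C(C)(C)C)CC[C@@H]1[C@@H](C(=O)OC(C)(C)C)C=C[C@@H]2C(C)(C)CCC[C@@]12C | intermediate
37 | C16 alcohol: ring as in 30; side chain CH2CH2–C(CH2OH)=CH–CO2t-Bu with CH2OH trans to the ester | CC(C)(C)OC(=O)/C=C(/CO)CC[C@@H]1[C@@H](C(=O)OC(C)(C)C)C=C[C@@H]2C(C)(C)CCC[C@@]12C | intermediate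
38 | C16 acetate: ring as in 30; side chain CH2CH2–C(CH2OAc)=CH–CO2t-Bu with CH2OAc trans to the ester | CC(=O)OC/C(=C/C(=O)OC(C)(C)C)CC[C@@H]1[C@@H](C(=O)OC(C)(C)C)C=C[C@@H]2C(C)(C)CCC[C@@]12C | intermediate
39 | (1R,2S,4aR,8aS)-1-[(E)-3-(acetoxymethyl)-4-carboxybut-3-en-1-yl]-5,5,8a-trimethyl-1,2,4a,5,6,7,8,8a-octahydronaphthalene-2-carboxylic acid (CNP0108723.1) | CC(=O)OC/C(=C/C(=O)O)CC[C@@H]1[C@@H](C(=O)O)C=C[C@@H]2C(C)(C)CCC[C@@]12C | target

**Step count and risks**

Total: 22 steps. Longest linear sequence: 20 steps (steps 1–16 and 19–22, from 5-chloropent-1-yne); steps 17–18 make the side-chain iodide.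

Steps most likely to fail:

1. Step 10. The crowded C5–C10 bond (a quaternary carbon forming next to a quaternary carbon) may form too slowly, so that the aluminium reagent strips the silyl group or the reaction halts after the first C–C bond, and competition of the ester for the Lewis acid could erode facial control. The fallback moves stereocontrol from the auxiliary to a catalyst at the aldehyde oxidation level. It sets out from enal 16, isolated after the first stage of step 7. Ketone-selective soft enolisation (TBSOTf, Et3N, CH2Cl2, –78 °C) should give the trienal silyl dienol ether F1. An intramolecular Diels–Alder reaction catalysed by a diphenylprolinol-derived oxazaborolidinium triflimide (CH2Cl2, –78 → –20 °C) should then give aldehyde 24 directly, so the route is rejoined at 24 and steps 8, 9, 11 and 12 fall away. The catalyst antipode is the one whose pre-transition-state model exposes the same face of C9=C10 as in step 10; this sense is not derived here and would be confirmed on the first run.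

2. Step 14. Ketone enolisation may outrun the ester enolisation that is needed at C8, leaving the equilibration incomplete, and prolonged exposure to base may start condensation. The fallback sets C8 by reagent-directed hydrogen delivery instead of equilibration and sets out from alcohol 23. Saegusa–Ito oxidation (Pd(OAc)2, MeCN, rt) of the silyl enol ether should give the 6-oxo-7-ene ester F2. Hydrogenation with [Ir(cod)(PCy3)(py)]PF6 (H2, CH2Cl2) is steered by the C11 hydroxyl, which lies on the face of the C10 methyl group, so hydrogen should add to C8 from that face and give keto alcohol F3 with the ester equatorial. Dess–Martin oxidation to keto aldehyde F4 and aldehyde-selective Wittig methylenation (Ph3PCH3Br, KOt-Bu, THF, –78 °C) return to 27.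

3. Step 11. Hydride may attack the hindered imide slowly or at the ring carbonyl of the auxiliary, and the alkoxide generated beside the cis ester may lactonise and then be over-reduced. The fallback avoids the alcohol altogether and sets out from 22. Transthioesterification (EtSH, n-BuLi, THF, 0 °C) should give S-ethyl thioester F5 with release of the auxiliary. Fukuyama reduction (Et3SiH, palladium on carbon, acetone, rt) should then give aldehyde 24, where the route is rejoined and step 12 is no longer needed.

**Further compounds**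

F1 | step 10 | tert-butyl (2E,4Z,10E)-4-(tert-butyldimethylsilyloxy)-6,6,10-trimethyl-12-oxododeca-2,4,10-trienoate | O=C/C=C(\C)CCCC(C)(C)/C=C(O[Si](C)(C)C(C)(C)C)/C=C/C(=O)OC(C)(C)C
F2 | step 14 | tert-butyl 1-(hydroxymethyl)-5,5,8a-trimethyl-4-oxo-1,4,4a,5,6,7,8,8a-octahydronaphthalene-2-carboxylate (C7=C8 ene, trans-fused) | OC[C@@H]1C(C(=O)OC(C)(C)C)=CC(=O)[C@@H]2C(C)(C)CCC[C@@]12C
F3 | step 14 | tert-butyl 1-(hydroxymethyl)-5,5,8a-trimethyl-4-oxodecahydronaphthalene-2-carboxylate (2-ester trans to 1-CH2OH) | OC[C@@H]1[C@@H](C(=O)OC(C)(C)C)CC(=O)[C@@H]2C(C)(C)CCC[C@@]12C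
F4 | step 14 | tert-butyl 1-formyl-5,5,8a-trimethyl-4-oxodecahydronaphthalene-2-carboxylate (2-ester trans to 1-CHO) | O=C[C@@H]1[C@@H](C(=O)OC(C)(C)C)CC(=O)[C@@H]2C(C)(C)CCC[C@@]12C
F5 | step 11 | S-ethyl thioester analogue of 22 (same configuration) | CCSC(=O)[C@@H]1[C@H](C(=O)OC(C)(C)C)C=C(O[Si](C)(C)C(C)(C)C)[C@@H]2C(C)(C)CCC[C@@]12C
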